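The constants of this chemistry are not on hand, so begin with the one you can read yourself from the grey run, and read it from the fraction of starting material left, not the fraction made.

in all of them: starting material 0.050 M; added ligand 0.33 mM; temperature 0 °C

| flask | second substrate | coupling partner | free catalyst | impurity | remark | time |
|---|---|---|---|---|---|---|
| grey | 0.025 M | 0.10 M | 120 µM | 33 µM | run made earlier |  |
| cedar | 0.0250 M | 0.0250 M | 80 µM | 8.0 µM |  | 10 min |
| maple | 0.0250 M | 0.100 M | 80 µM | 33 µM |  | 10 min |

grey run (percent of the starting material charged)

| time / min | target / % |
|---|---|
| 1.33 | 25.5 |
| 2.50 | 42.0 |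
| 4.00 | 57.7 |
| 5.00 | 66.2 |
| 6.00 | 72.6 |

(scatter of a reading: 0.3 percentage points)

- no earlier run changes the charge of free catalyst; that part of a forecast is a guess
- no earlier run changes the charge of impurity; that part of a forecast is a guess

- which of the two ends with the higher amount of target, in percent of the starting material charged ("neither" if they lie within 2 percentage points) (cedar / maple / neither)
- target at the end, in percent of the starting material charged, cedar
- target at the end, in percent of the starting material charged, maple

Grey leaves 74.5% after 1.33 min and 27.4% after 6.00 min. The logarithm of that fraction over the time gives 0.221 min⁻¹ at the first reading and 0.216 min⁻¹ at the last, so one first-order constant carries grey.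

Now the clash. Carried over to cedar, that constant reckons to 11.5% of its starting material left after 10 min. But call the charge of coupling partner over the charge of starting material the partner ceiling: in cedar it is 50.0%, and with one coupling partner per target, at least 50.0% stays.

Both numbers stand, for different things. One is pace, the other budget, and the larger fraction left is the one to believe. Grey's ceiling is 200%, more than its whole charge of starting material, so grey's steady constant says nothing about a budget. In cedar, coupling partner is the limiting reagent.

My figure for cedar is therefore a bound, not a value: target no more than 50.0%. Grey's readings are of target, so they do not show whether coupling partner goes elsewhere. Maple has grey's ceiling, and half the grey constant, a guess since no earlier run changes free catalyst, reckons to 66.0% target there, more than cedar's bound, so I expect maple ahead.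

The forecast also puts maple ahead, with cedar at 49% and maple at 71%. Its grounds for cedar: “0.025 M partner caps target at 50% if consumed 1:1”. Its cedar number is about what you get with all of the coupling partner turned into target.

Cedar ends at 31.7% and maple at 67.4%, so maple is higher, and cedar stands 17 percentage points below the forecast.

    starting material + free catalyst ⇌ catalyst intermediate A (K = 330 M⁻¹, k = 102 M⁻¹ s⁻¹, Ea = 46.0 kJ mol⁻¹, ΔH = −58.0 kJ mol⁻¹)
    coupling partner + catalyst intermediate A → free catalyst + target (k = 1050 M⁻¹ s⁻¹, Ea = 38.0 kJ mol⁻¹)
    second substrate + free catalyst ⇌ catalyst intermediate B (K = 68.0 M⁻¹, k = 176 M⁻¹ s⁻¹, Ea = 35.0 kJ mol⁻¹, ΔH = −69.0 kJ mol⁻¹)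
    coupling partner + catalyst intermediate B → free catalyst + second product (k = 748 M⁻¹ s⁻¹, Ea = 37.0 kJ mol⁻¹)
    free catalyst + added ligand ⇌ idle complex, settled at all times (K = 4900 M⁻¹, ΔH = −44.0 kJ mol⁻¹)
    free catalyst + impurity → spent catalyst (k = 13700 M⁻¹ s⁻¹, Ea = 17.0 kJ mol⁻¹)
    (constants at 0 °C)

At 10.0 min cedar holds 0% of its coupling partner, and second product accounts for 36.7% of that charge. Target over ceiling gives the share of coupling partner that reached target, 63.3% in cedar. The neighbour of cedar charged with 0.062 M of coupling partner has a ceiling of 124%. At cedar's share that comes to 78.5%, and that flask ends at 78.8%.

Readings and results were generated by integration with made-up constants, noise included.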